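Target: 6,7-dihydroxy-5-[(7-hydroxy-2-oxo-2H-chromen-6-yl)oxy]-2H-chromen-2-one (17). Coumarin locants are used throughout. Primed locants and "ring A" refer to the benzene ring of the 7'-hydroxycoumarin unit; unprimed locants and "ring B" refer to the benzene ring of the 6,7-dihydroxycoumarin unit. Compound numbers refer to the list after the steps.

## Analysis of the target

The target is made of two coumarins joined by a diaryl ether between C5 of one unit and O6' of the other. It has no stereocentre and no element of chirality that needs control. Both lactones open with hydroxide or amines, both C3=C4 bonds are Michael acceptors, and the free catechol of ring B is easily oxidised, so the three hydroxyls are best carried as ethers until the last step. Ring B is the hard part: five of its six carbons are substituted, four of them (C5, C6, C7, C8a) by oxygen, and the ether oxygen on C5 sits between C4a and C6. A route from an aromatic precursor would have to tell several neighbouring oxygens apart and arylate a phenol with two ortho substituents. Ring A, by contrast, has exactly the substitution pattern of isoscopoletin. The strategy rests on the pattern of ring B: oxygen on C8a, C6, C5 and C7, carbon on C4a, and the only hydrogen on C8. A vinylketene carrying an alkoxy group, an aryloxy group and an alkyl terminus supplies C8a, C6, C5 and C4a in that order, and an ynol ether supplies C8 and C7, so ring B can be built last around an ether oxygen that is already in place.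

## Retrosynthetic reasoning

**17 to 16.** The three O–H bonds of 17 are traced back to one ethyl and two methyl ethers in 16. Cutting the O–alkyl bonds last keeps the catechol masked through the oxidative step before it. The forward reaction has to cleave three alkyl aryl ethers while leaving the diaryl ether and both lactones intact.

**16 to 15 to 14.** In the pyranone fused to ring B, the C3=C4 double bond is removed (16 to dihydrocoumarin 15) and the O1–C2 acyl bond is then cut (15 to phenol ester 14). A saturated propanoate chain is an inert spectator in the ring-forming step, whereas an acrylate would itself be attacked by a ketene or an amine. The forward steps are a lactonisation and a dehydrogenation at a benzylic carbon activated by the electron-rich ring.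

**14 to 8 and 9.** Ring B is cut at C8–C8a, C6–C7 and C4a–C8a. This separates a two-carbon piece (C7–C8, compound 9) from a four-carbon piece (C8a–C6–C5–C4a, carried by 8 with C8a as the acyl carbon). The cut is made here because it leaves the C5–O ether bond untouched and lets polarity place every substituent. The forward reaction has to turn 8 into vinylketene 10 by 1,4-dehydrochlorination, join 10 to 9 as cyclobutenone 11, open 11 to dienylketene 12, close 12 to dienone 13, and tautomerise 13 to 14. What is gained is that the crowded arene is never functionalised: all of its substituents arrive on acyclic carbon.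

**8 to 7 to 6.** The acyl chloride goes back to acid 7 and then to tert-butyl ester 6. The tert-butyl ester is chosen because it is removed by acid in the presence of the chain methyl ester, so only the conjugated carboxyl is activated.

**6 to 4 and 5.** The bond between the enoate β-carbon and the phenol oxygen is cut, giving chloro enoate 4 and phenol 5. The future diaryl ether is therefore formed by addition–elimination on an acyclic sp2 carbon, where the crowding of ring B does not yet exist. Ring A and its pyranone come complete with 5.

**4 to 3 to 1 and 2.** The C–Cl bond of 4 goes back to the ketone of β-keto ester 3, and the C2–C3 bond of 3 is cut into the enolate of 1 and acid chloride 2. In the final skeleton, 1 supplies C8a and C6 with its methoxy group, 2 supplies C5, C4a, C4, C3 and C2, and 9 supplies C7 and C8.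

## Alternatives that were turned down

**Alternative 1:** Both pyranones are disconnected at their O1–C8a bonds, which leads back to bis-cinnamic acid A2.
- **Forward key step:** Under flavin photocatalysis in air, each (E)-cinnamic acid is isomerised and its carboxylate oxygen closes oxidatively onto the ortho ring carbon. This gives trimethyl ether A1, and global demethylation then gives 17.
- **For:** This is the shortest route by a wide margin, roughly four steps against nine. A2 comes from a diaryl ether dialdehyde by a twofold Knoevenagel–Doebner condensation. The key reaction is documented for electron-rich cinnamic acids. In ring B only one ortho carbon is free, and it is para to a methoxy group.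
- **Against:** The diaryl ether still has to be made on a ring B carbon flanked by two substituents. In ring A the closure must choose between two free ortho carbons. Both are meta to the methoxy group, so the choice depends only on a para-versus-ortho preference relative to the aryloxy oxygen. Two oxidative closures must also succeed on one molecule, and the first-formed coumarin is itself a chromophore.
- **Comparison:** Alternative 1 is stronger on step count and on precedent for its key step. The chosen strategy offers in exchange a ring B whose substituents are fixed by connectivity and not by the site preference of an oxidation, and a ring A taken intact from 5. The ring B half of this idea, where the regiochemistry is unambiguous, is kept as the fallback for the key step.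

**Alternative 2:** The benzene of ring A is disconnected at C5'–C6' and C4a'–C8a' into bis(silyloxy)diene A4 and propynal A5.
- **Forward key step:** A Diels–Alder addition of A4 to A5, followed by elimination of the acetal methoxy group and desilylation, gives salicylaldehyde A3. A Wittig or Knoevenagel closure of the pyranone and demethylation would complete 17.
- **For:** Regiochemistry is set by the polarised diene, just as polarity sets it in the chosen route. Cycloaromatisations of this diene class are known, so its ring-forming step has closer precedent. A3 is one step from a coumarin and delivers the 7'-hydroxyl free. The step count is comparable.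
- **Against:** The route needs 5-hydroxy-6,7-dimethoxycoumarin A6. A6 already contains the whole contiguous oxygenation problem of ring B and has to be O-alkylated at its hindered hydroxyl. A4 carries an aryloxy group on its nucleophilic terminus, which lowers its reactivity. Forming A4 requires strong base in the presence of a coumarin. A5 is volatile and polymerises easily.
- **Comparison:** Alternative 2 is equal on regiocontrol and stronger on precedent. It builds the simple ring and has to obtain the difficult one ready-made, whereas the chosen strategy starts from the simple coumarin 5 and builds the difficult ring.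

**Alternative 3:** The benzene of ring A is disconnected at C5'–C6', C4a'–C8a' and C8'–C8a' into the Cr(CO)5 carbene complex A8, methyl pent-4-ynoate A9 and one carbonyl ligand.
- **Forward key step:** A Dötz benzannulation (alkyne insertion, carbonyl insertion, electrocyclisation of the chromium-bound dienylketene) gives phenol A7. The endgame would be the same as in the chosen route: lactonisation, dehydrogenation, demethylation.
- **For:** The ring-forming step is well established, and with a terminal alkyne the larger substituent reliably ends next to the new hydroxyl. On precedent it is stronger than the chosen key step.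
- **Against:** A6 is needed again. An aryloxy carbene complex has to be made by exchange with a hindered, weakly nucleophilic phenol, and such complexes are more electrophilic and less stable than alkoxy ones. Chromium is used stoichiometrically. The para-dioxygenated phenol A7 is sensitive to the oxidative work-up normally used to remove the metal.
- **Comparison:** The chosen route uses the same dienylketene and 6π logic without a metal, without A6, and with the ether bond formed on an unhindered acyclic carbon.

Key step: step 6

Assumption: the tetrasubstituted alkene of 4, 6, 7 and 8 and the trisubstituted alkene of 10, 11 and 12 are drawn as single geometric isomers for definiteness. Either isomer or a mixture is expected to serve, because both geometries are lost before 14.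

## Route

Step 1
Reactants: 1 tert-butyl 2-methoxyacetate; 2 methyl 5-chloro-5-oxopentanoate
Product: 3 1-tert-butyl 7-methyl 2-methoxy-3-oxoheptanedioate (racemic)
Conditions: 1 (2 equiv), LiN(iPr)2 (2 equiv), THF, −78 °C; then 2 (1 equiv), −78 to −40 °C; aq. NH4Cl
Reagents that add atoms: none
Why: Claisen-type C-acylation of the lithium enolate of 1 by the acid chloride of 2, which is far more electrophilic than its methyl ester; the second equivalent of enolate takes up the acidic proton of 3 and so prevents double acylation.

Step 2
Reactants: 3 1-tert-butyl 7-methyl 2-methoxy-3-oxoheptanedioate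
Product: 4 1-tert-butyl 7-methyl (2E)-3-chloro-2-methoxyhept-2-enedioate
Conditions: Ph3PCl2, Et3N, CH2Cl2, 0 °C to rt
Reagents that add atoms: dichlorotriphenylphosphorane, ClP(Cl)(c1ccccc1)(c1ccccc1)c1ccccc1
Why: Conversion of a β-keto ester into a β-chloro enoate: the enol oxygen is activated as an oxyphosphonium salt and chloride displaces triphenylphosphine oxide by addition–elimination; the amine keeps the medium non-acidic, so the tert-butyl ester should survive.

Step 3
Reactants: 4 1-tert-butyl 7-methyl (2E)-3-chloro-2-methoxyhept-2-enedioate; 5 isoscopoletin (6-hydroxy-7-methoxy-2H-chromen-2-one)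
Product: 6 1-tert-butyl 7-methyl (2E)-2-methoxy-3-[(7-methoxy-2-oxo-2H-chromen-6-yl)oxy]hept-2-enedioate
Conditions: Cs2CO3, DMF, 50–60 °C
Reagents that add atoms: none
Why: Nucleophilic vinylic substitution by addition–elimination: the caesium phenoxide of 5 adds to the β-carbon of the chloro enoate and chloride leaves, with the ester as the activating group; the lactone and both esters should tolerate anhydrous carbonate.

Step 4
Reactants: 6 1-tert-butyl 7-methyl (2E)-2-methoxy-3-[(7-methoxy-2-oxo-2H-chromen-6-yl)oxy]hept-2-enedioate
Product: 7 (2E)-2,7-dimethoxy-3-[(7-methoxy-2-oxo-2H-chromen-6-yl)oxy]-7-oxohept-2-enoic acid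
Conditions: TFA, CH2Cl2, 0 °C to rt
Reagents that add atoms: none
Why: Acidolysis of the tert-butyl ester through the tert-butyl cation; in the absence of water the methyl ester, the lactone and the push–pull enol ether are expected to be untouched.

Step 5
Reactants: 7 (2E)-2,7-dimethoxy-3-[(7-methoxy-2-oxo-2H-chromen-6-yl)oxy]-7-oxohept-2-enoic acid
Product: 8 methyl (5E)-7-chloro-6-methoxy-5-[(7-methoxy-2-oxo-2H-chromen-6-yl)oxy]-7-oxohept-5-enoate
Conditions: (COCl)2, DMF (cat.), CH2Cl2, 0 °C to rt; concentrate, use crude
Reagents that add atoms: oxalyl chloride, O=C(Cl)C(Cl)=O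
Why: Standard Vilsmeier-catalysed conversion of a carboxylic acid into its chloride; all by-products are volatile, so 8 can be taken on without purification.

Step 6
Reactants: 8 methyl (5E)-7-chloro-6-methoxy-5-[(7-methoxy-2-oxo-2H-chromen-6-yl)oxy]-7-oxohept-5-enoate; 9 ethoxyethyne
Product: 14 methyl 3-{4-ethoxy-6-hydroxy-3-methoxy-2-[(7-methoxy-2-oxo-2H-chromen-6-yl)oxy]phenyl}propanoate, via vinylketene 10 (not isolated), via 3-ethoxycyclobutenone 11 (not isolated), via dienylketene 12 (not isolated), via cyclohexadienone 13 (not isolated)
Conditions: 9 (excess), Et3N (slow addition), PhMe, rt to 45 °C; then volatiles removed, PhMe, 110 °C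
Reagents that add atoms: none
Why: Proposed new method: Et3N removes HCl from 8 by taking a C4 hydrogen (the α-carbon is fully substituted, so no other acidic position competes) and gives vinylketene 10. The unsubstituted, nucleophilic carbon of ynol ether 9 attacks the ketene carbon, and the (2+2) adduct across the ketene C=C is 3-ethoxycyclobutenone 11. On heating, 11 opens in a conrotatory 4π process in which the methoxy group on the sp3 carbon turns outward and the alkenyl group inward, so dienylketene 12 has its ketene and its alkenyl terminus on the same side of the central double bond. A thermal disrotatory 6π electrocyclisation joins the ketene carbon to the former C4 of 8, which closes the six-membered carbocycle at C4a–C8a, and enolisation of dienone 13 gives phenol 14. The closest known reactions are the Danheiser benzannulation of vinylketenes with alkoxy- and siloxyalkynes, the amine-induced 1,4-dehydrochlorination of α,β-unsaturated acid chlorides to vinylketenes, and the thermal opening of 4-alkenyl-4-alkoxycyclobutenones. No stereocentre remains: the racemic centres of 11 and 13 are destroyed by ring opening and tautomerisation. The step needs (2+2) periselectivity at the ketene C=C, which vinylketenes generally show, and head-to-tail regiochemistry, which the polarisation of 9 secures, so the ethoxy carbon ends meta to the hydroxyl and C8 is the only ring CH. Running the cycloaddition at low temperature and the electrocyclic cascade only afterwards should keep the phenol from meeting unreacted ketene.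

Step 7
Reactants: 14 methyl 3-{4-ethoxy-6-hydroxy-3-methoxy-2-[(7-methoxy-2-oxo-2H-chromen-6-yl)oxy]phenyl}propanoate
Product: 15 7-ethoxy-6-methoxy-5-[(7-methoxy-2-oxo-2H-chromen-6-yl)oxy]-3,4-dihydro-2H-chromen-2-one
Conditions: p-TsOH·H2O (cat.), PhMe, reflux
Reagents that add atoms: none
Why: Acid-catalysed lactonisation (intramolecular transesterification) of an ortho-hydroxy dihydrocinnamate; six-membered ring formation and removal of methanol drive it.

Step 8
Reactants: 15 7-ethoxy-6-methoxy-5-[(7-methoxy-2-oxo-2H-chromen-6-yl)oxy]-3,4-dihydro-2H-chromen-2-one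
Product: 16 7-ethoxy-6-methoxy-5-[(7-methoxy-2-oxo-2H-chromen-6-yl)oxy]-2H-chromen-2-one
Conditions: DDQ, 1,4-dioxane, reflux
Reagents that add atoms: none
Why: DDQ dehydrogenation of a 3,4-dihydrocoumarin: hydride is abstracted from benzylic C4, which is para to the ethoxy group and ortho to two oxygen-bearing carbons, and loss of the C3 proton gives the conjugated pyranone.

Step 9
Reactants: 16 7-ethoxy-6-methoxy-5-[(7-methoxy-2-oxo-2H-chromen-6-yl)oxy]-2H-chromen-2-one
Product: 17 6,7-dihydroxy-5-[(7-hydroxy-2-oxo-2H-chromen-6-yl)oxy]-2H-chromen-2-one
Conditions: BBr3 (excess), CH2Cl2, −78 °C to rt; then MeOH, H2O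
Reagents that add atoms: none
Why: Lewis-acid cleavage of alkyl aryl ethers by BBr3, with bromide attacking the alkyl carbon of the boron-complexed ether; a diaryl ether cannot be cleaved this way and the lactones are restored on aqueous work-up.

## Compound list

1 | tert-butyl 2-methoxyacetate | COCC(=O)OC(C)(C)C | starting material
2 | methyl 5-chloro-5-oxopentanoate | COC(=O)CCCC(Cl)=O | starting material
3 | 1-tert-butyl 7-methyl 2-methoxy-3-oxoheptanedioate (racemic) | COC(=O)CCCC(=O)C(OC)C(=O)OC(C)(C)C | intermediate
4 | 1-tert-butyl 7-methyl (2E)-3-chloro-2-methoxyhept-2-enedioate | COC(=O)CCC/C(Cl)=C(\OC)C(=O)OC(C)(C)C | intermediate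
5 | isoscopoletin (6-hydroxy-7-methoxy-2H-chromen-2-one) | COc1cc2oc(=O)ccc2cc1O | starting material
6 | 1-tert-butyl 7-methyl (2E)-2-methoxy-3-[(7-methoxy-2-oxo-2H-chromen-6-yl)oxy]hept-2-enedioate | COC(=O)CCC/C(Oc1cc2ccc(=O)oc2cc1OC)=C(\OC)C(=O)OC(C)(C)C | intermediate
7 | (2E)-2,7-dimethoxy-3-[(7-methoxy-2-oxo-2H-chromen-6-yl)oxy]-7-oxohept-2-enoic acid | COC(=O)CCC/C(Oc1cc2ccc(=O)oc2cc1OC)=C(\OC)C(O)=O | intermediate
8 | methyl (5E)-7-chloro-6-methoxy-5-[(7-methoxy-2-oxo-2H-chromen-6-yl)oxy]-7-oxohept-5-enoate | COC(=O)CCC/C(Oc1cc2ccc(=O)oc2cc1OC)=C(\OC)C(Cl)=O | intermediate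
9 | ethoxyethyne | CCOC#C | starting material
10 | methyl (4Z)-6-methoxy-5-[(7-methoxy-2-oxo-2H-chromen-6-yl)oxy]-7-oxohepta-4,6-dienoate (vinylketene; formed in step 6 and not isolated) | O=C=C(OC)/C(Oc1cc2ccc(=O)oc2cc1OC)=C/CCC(=O)OC | intermediate
11 | methyl (4Z)-5-(2-ethoxy-1-methoxy-4-oxocyclobut-2-en-1-yl)-5-[(7-methoxy-2-oxo-2H-chromen-6-yl)oxy]pent-4-enoate (racemic; formed in step 6 and not isolated) | CCOC1=CC(=O)C1(OC)/C(Oc2cc3ccc(=O)oc3cc2OC)=C/CCC(=O)OC | intermediate
12 | methyl (4Z,6Z)-7-ethoxy-6-methoxy-5-[(7-methoxy-2-oxo-2H-chromen-6-yl)oxy]-9-oxonona-4,6,8-trienoate (dienylketene; formed in step 6 and not isolated) | O=C=C/C(OCC)=C(OC)\C(Oc1cc2ccc(=O)oc2cc1OC)=C\CCC(=O)OC | intermediate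
13 | methyl 3-{4-ethoxy-3-methoxy-2-[(7-methoxy-2-oxo-2H-chromen-6-yl)oxy]-6-oxocyclohexa-2,4-dien-1-yl}propanoate (racemic; formed in step 6 and not isolated) | COC(=O)CCC1C(=O)C=C(OCC)C(OC)=C1Oc1cc2ccc(=O)oc2cc1OC | intermediate
14 | methyl 3-{4-ethoxy-6-hydroxy-3-methoxy-2-[(7-methoxy-2-oxo-2H-chromen-6-yl)oxy]phenyl}propanoate | COC(=O)CCc1c(O)cc(OCC)c(OC)c1Oc1cc2ccc(=O)oc2cc1OC | intermediate
15 | 7-ethoxy-6-methoxy-5-[(7-methoxy-2-oxo-2H-chromen-6-yl)oxy]-3,4-dihydro-2H-chromen-2-one | O=C1CCc2c(O1)cc(OCC)c(OC)c2Oc1cc2ccc(=O)oc2cc1OC | intermediate
16 | 7-ethoxy-6-methoxy-5-[(7-methoxy-2-oxo-2H-chromen-6-yl)oxy]-2H-chromen-2-one | O=c1ccc2c(o1)cc(OCC)c(OC)c2Oc1cc2ccc(=O)oc2cc1OC | intermediate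
17 | 6,7-dihydroxy-5-[(7-hydroxy-2-oxo-2H-chromen-6-yl)oxy]-2H-chromen-2-one | O=c1ccc2cc(Oc3c(O)c(O)cc4oc(=O)ccc34)c(O)cc2o1 | target

## Step count and risks

Total: 9 steps. Longest linear sequence: 9 steps (1 or 2 to 17); 5 and 9 enter as single compounds.

**Step 6 (key step).**
- **Risk:** The vinylketene may be consumed by amine-catalysed dimerisation, oligomerisation or acylammonium pathways faster than the ynol ether captures it. The 3-ethoxycyclobutenone may also resist ring opening below the temperature at which it decomposes. If the two stages overlap, the phenol may be acylated by unreacted ketene.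
- **Fallback (known chemistry, abandons the benzannulation):** This sets out from 5 and returns at 17. Nucleophilic aromatic substitution of 5 on 2-fluoro-3,4-dimethoxybenzaldehyde (COc1ccc(C=O)c(F)c1OC; K2CO3, DMF, 120 °C) should give 3,4-dimethoxy-2-[(7-methoxy-2-oxo-2H-chromen-6-yl)oxy]benzaldehyde F1. Knoevenagel–Doebner condensation (malonic acid, pyridine, piperidine cat., 100 °C) should give the (E)-cinnamic acid F2. Flavin-photocatalysed aerobic lactonisation should then close O1–C8a at the only free ortho carbon and give the trimethyl ether F3 (the same compound as A1). BBr3 in CH2Cl2 converts F3 into 17.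

**Step 3.**
- **Risk:** Addition of the ortho-methoxy phenoxide to a tetrasubstituted β-carbon may be slow, because the α-methoxy group lowers its electrophilicity. Base-induced dehydrochlorination toward an allenoate and migration of the double bond out of conjugation can then compete.
- **Fallback:** This sets out from 3 and returns at 6, and it also bypasses step 2. Compound 3 is converted into the enol triflate 1-tert-butyl 7-methyl (2E)-2-methoxy-3-{[(trifluoromethyl)sulfonyl]oxy}hept-2-enedioate F4 (NaH, Tf2O, CH2Cl2, 0 °C). F4 is then coupled with 5 under palladium catalysis (Pd(OAc)2, 2-(di-tert-butylphosphino)biphenyl, K3PO4, PhMe, 80 °C), the known C–O coupling of phenols with alkenyl triflates.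

**Step 8.**
- **Risk:** Hydride abstraction may be incomplete, or the quinone may form adducts with, or over-oxidise, the electron-rich trialkoxyarene.
- **Fallback:** This sets out from 15 and returns at 16. The lactone enolate (LiN(SiMe3)2, THF, −78 °C) is selenenylated with PhSeCl to give 7-ethoxy-6-methoxy-5-[(7-methoxy-2-oxo-2H-chromen-6-yl)oxy]-3-(phenylselanyl)-3,4-dihydro-2H-chromen-2-one F5 (racemic). Oxidation with H2O2 (CH2Cl2, 0 °C) and syn-elimination of the selenoxide toward benzylic C4 gives 16.

**Step 1.**
- **Risk:** The α-alkoxy ester enolate may be O-acylated or may decompose, and proton transfer from the product may stall the conversion.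
- **Fallback:** This sets out from 2 and returns at 3.
  - Acylation of Meldrum's acid with 2 (pyridine, CH2Cl2, 0 °C) gives methyl 5-(2,2-dimethyl-4,6-dioxo-1,3-dioxan-5-ylidene)-5-hydroxypentanoate F6.
  - Heating F6 with tert-butanol in PhMe gives 1-tert-butyl 7-methyl 3-oxoheptanedioate F7.
  - Diazo transfer (4-acetamidobenzenesulfonyl azide, Et3N, MeCN) gives 1-tert-butyl 7-methyl 2-diazo-3-oxoheptanedioate F8.
  - Rh2(OAc)4-catalysed O–H insertion into methanol (CH2Cl2, rt) gives 3.

## Further compounds

F1 | step 6 | 3,4-dimethoxy-2-[(7-methoxy-2-oxo-2H-chromen-6-yl)oxy]benzaldehyde | COc1ccc(C=O)c(Oc2cc3ccc(=O)oc3cc2OC)c1OC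
F2 | step 6 | (2E)-3-{3,4-dimethoxy-2-[(7-methoxy-2-oxo-2H-chromen-6-yl)oxy]phenyl}prop-2-enoic acid | COc1ccc(/C=C/C(O)=O)c(Oc2cc3ccc(=O)oc3cc2OC)c1OC
F3 | step 6 | 6,7-dimethoxy-5-[(7-methoxy-2-oxo-2H-chromen-6-yl)oxy]-2H-chromen-2-one | COc1cc2oc(=O)ccc2cc1Oc1c(OC)c(OC)cc2oc(=O)ccc12
F4 | step 3 | 1-tert-butyl 7-methyl (2E)-2-methoxy-3-{[(trifluoromethyl)sulfonyl]oxy}hept-2-enedioate | COC(=O)CCC/C(OS(=O)(=O)C(F)(F)F)=C(\OC)C(=O)OC(C)(C)C
F5 | step 8 | 7-ethoxy-6-methoxy-5-[(7-methoxy-2-oxo-2H-chromen-6-yl)oxy]-3-(phenylselanyl)-3,4-dihydro-2H-chromen-2-one (racemic) | O=C1C([Se]c2ccccc2)Cc2c(O1)cc(OCC)c(OC)c2Oc1cc2ccc(=O)oc2cc1OC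
F6 | step 1 | methyl 5-(2,2-dimethyl-4,6-dioxo-1,3-dioxan-5-ylidene)-5-hydroxypentanoate | COC(=O)CCCC(O)=C1C(=O)OC(C)(C)OC1=O
F7 | step 1 | 1-tert-butyl 7-methyl 3-oxoheptanedioate | COC(=O)CCCC(=O)CC(=O)OC(C)(C)C
F8 | step 1 | 1-tert-butyl 7-methyl 2-diazo-3-oxoheptanedioate | COC(=O)CCCC(=O)C(=[N+]=[N-])C(=O)OC(C)(C)C
A1 | alternative 1 | 6,7-dimethoxy-5-[(7-methoxy-2-oxo-2H-chromen-6-yl)oxy]-2H-chromen-2-one | COc1cc2oc(=O)ccc2cc1Oc1c(OC)c(OC)cc2oc(=O)ccc12
A2 | alternative 1 | (2E)-3-{2-[5-[(1E)-2-carboxyethenyl]-2-methoxyphenoxy]-3,4-dimethoxyphenyl}prop-2-enoic acid | OC(=O)/C=C/c1ccc(OC)c(Oc2c(OC)c(OC)ccc2/C=C/C(O)=O)c1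
A3 | alternative 2 | 5-[(6,7-dimethoxy-2-oxo-2H-chromen-5-yl)oxy]-2,4-dihydroxybenzaldehyde | O=Cc1cc(Oc2c(OC)c(OC)cc3oc(=O)ccc23)c(O)cc1O
A4 | alternative 2 | 6,7-dimethoxy-5-{[(1Z,3Z)-4-methoxy-2,4-bis(trimethylsilyloxy)buta-1,3-dien-1-yl]oxy}-2H-chromen-2-one | CO/C(O[Si](C)(C)C)=C/C(O[Si](C)(C)C)=C/Oc1c(OC)c(OC)cc2oc(=O)ccc12
A5 | alternative 2 | propynal | C#CC=O
A6 | alternative 2 | 5-hydroxy-6,7-dimethoxy-2H-chromen-2-one | COc1cc2oc(=O)ccc2c(O)c1OC
A7 | alternative 3 | methyl 3-{5-[(6,7-dimethoxy-2-oxo-2H-chromen-5-yl)oxy]-2-hydroxy-4-methoxyphenyl}propanoate | COC(=O)CCc1cc(Oc2c(OC)c(OC)cc3oc(=O)ccc23)c(OC)cc1O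
A8 | alternative 3 | pentacarbonyl{[(6,7-dimethoxy-2-oxo-2H-chromen-5-yl)oxy](1-methoxyethenyl)methylidene}chromium, (CO)5Cr=C(OAr)C(OMe)=CH2 | COC(=C)C(Oc1c(OC)c(OC)cc2oc(=O)ccc12)=[Cr](=C=O)(=C=O)(=C=O)(=C=O)=C=O
A9 | alternative 3 | methyl pent-4-ynoate | C#CCCC(=O)OC
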